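**Strategy.** The seven-membered ring is read as a four-carbon diene (C8–C9–C10–C1) joined to a three-carbon oxyallyl unit (C5–C6–C7); the cyclopentane atoms C2–C3–C4 are the tether between them (daucane numbering, defined below). Two features are exploited: the C6 oxygen lies between C5 and C7, and C4, next to C5, bears a tertiary oxygen, the footprint of an α,β-epoxy ketone. A silyl-triflate-triggered intramolecular (4+3) cycloaddition of epoxy enol silane 13 therefore forms C1–C5 and C7–C8 in one operation, closes both rings, sets C1, C5 and C8 and turns the epoxide oxygen into the C4 hydroxyl. The precursor is an open-chain epoxy triene made through a dihydropyranone that relays chirality from C2 to C4 and C5.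

Key step: step 10

Numbering: every compound carries the carbon numbers of the bicyclic product (C1 = ring-fusion carbon with the methyl group, C2 = CH–O of the five-membered ring, C3 = CH2, C4 = C(O)(isopropyl), C5 = ring-fusion CH, C6 next to C5, then C7, C8, C9, and C10 next to C1). α is the face that holds the C1 methyl group and H-5, β the other face. In this numbering the target is (1R,2S,4S,5R,6R,8S,9R,10R).

Assumption: the (S,S)-enantiomer of the bisphosphoramide catalyst in step 3 is taken as the one that directs the enol silane to the Si face of aldehyde 3; should the opposite sense apply, its antipode is used and nothing else changes.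

**Step 1**
Reactants: 1 (E)-but-2-enal; 2 2-(triphenylphosphoranylidene)propanal
Product: 3 (2E,4E)-2-methylhexa-2,4-dienal
Conditions: toluene, 80 °C
Reagents that add atoms: none
Why: Wittig olefination with a formyl-stabilised ylide, which should react with the aldehyde of 1 and give the (E)-trisubstituted enal.

**Step 2**
Reactants: 4 3-methylbutan-2-one
Product: 5 3-methyl-2-(trimethylsilyloxy)but-1-ene
Conditions: LiN(iPr)2, THF, −78 °C; Me3SiCl
Reagents that add atoms: chlorotrimethylsilane, C[Si](C)(C)Cl
Why: kinetic deprotonation at the methyl group and O-silylation give the less substituted silyl enol ether.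

**Step 3**
Reactants: 3 (2E,4E)-2-methylhexa-2,4-dienal; 5 3-methyl-2-(trimethylsilyloxy)but-1-ene
Product: 6 (5S,6E,8E)-5-hydroxy-2,6-dimethyldeca-6,8-dien-3-one
Conditions: SiCl4, (S,S)-bisphosphoramide catalyst [two (S)-N,N'-dimethyl-1,1'-binaphthyl-2,2'-diamine-derived cyclic phosphoric triamides linked through N,N'-dimethylpentane-1,5-diamine] (5 mol%), iPr2NEt (10 mol%), CH2Cl2, −78 °C; aq. NaHCO3
Reagents that add atoms: none
Why: Lewis-base-activated SiCl4 Mukaiyama aldol addition (Denmark type) adds 1,2 to the conjugated aldehyde, and the chiral silicon cation should expose the Si face so that C2 is formed as (S).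

**Step 4**
Reactants: 6 (5S,6E,8E)-5-hydroxy-2,6-dimethyldeca-6,8-dien-3-one; 7 2-(diethoxyphosphoryl)acetic acid
Product: 8 (5S,6E,8E)-2,6-dimethyl-3-oxodeca-6,8-dien-5-yl 2-(diethoxyphosphoryl)acetate
Conditions: N,N'-dicyclohexylcarbodiimide, 4-(dimethylamino)pyridine (cat.), CH2Cl2, 0 °C
Reagents that add atoms: none
Why: Steglich esterification of the secondary alcohol under conditions mild enough to avoid β-elimination.

**Step 5**
Reactants: 8 (5S,6E,8E)-2,6-dimethyl-3-oxodeca-6,8-dien-5-yl 2-(diethoxyphosphoryl)acetate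
Product: 9 (6S)-6-[(2E,4E)-hexa-2,4-dien-2-yl]-4-(propan-2-yl)-5,6-dihydro-2H-pyran-2-one
Conditions: LiCl, iPr2NEt, MeCN, rt
Reagents that add atoms: none
Why: intramolecular Horner–Wadsworth–Emmons reaction (Masamune–Roush conditions) onto the isopropyl ketone; the six-membered ring fixes the C4=C5 geometry with the carbonyl cis to C3.

**Step 6**
Reactants: 9 (6S)-6-[(2E,4E)-hexa-2,4-dien-2-yl]-4-(propan-2-yl)-5,6-dihydro-2H-pyran-2-one
Product: 10 (1R,4S,6S)-4-[(2E,4E)-hexa-2,4-dien-2-yl]-6-(propan-2-yl)-3,7-dioxabicyclo[4.1.0]heptan-2-one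
Conditions: 30% H2O2, NaOH, MeOH, 0 °C; pH 7 phosphate buffer
Reagents that add atoms: hydrogen peroxide, OO
Why: Weitz–Scheffer nucleophilic epoxidation touches only the electron-poor lactone alkene, and axial attack of hydroperoxide at C4 anti to the pseudo-equatorial dienyl group at C2 should give the trans epoxide, setting C4 and C5.

**Step 7**
Reactants: 10 (1R,4S,6S)-4-[(2E,4E)-hexa-2,4-dien-2-yl]-6-(propan-2-yl)-3,7-dioxabicyclo[4.1.0]heptan-2-one
Product: 11 1-{(2R,3S)-3-[(2S,3E,5E)-2-hydroxy-3-methylhepta-3,5-dien-1-yl]-3-(propan-2-yl)oxiran-2-yl}ethan-1-one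
Conditions: MeLi (1.05 equiv), THF, −78 °C; aq. NH4Cl
Reagents that add atoms: methyllithium, [Li]C
Why: single addition of the organolithium to the lactone carbonyl (the lithium lactolate is stable at −78 °C) brings in C7 and frees the C2 hydroxyl, the product being in equilibrium with its lactol.

**Step 8**
Reactants: 11 1-{(2R,3S)-3-[(2S,3E,5E)-2-hydroxy-3-methylhepta-3,5-dien-1-yl]-3-(propan-2-yl)oxiran-2-yl}ethan-1-one
Product: 12 triethylsilyl ether of 11
Conditions: Et3SiCl, imidazole, DMF, 0 °C
Reagents that add atoms: chlorotriethylsilane, CC[Si](Cl)(CC)CC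
Why: silylation of the secondary hydroxyl of the open form drains the lactol equilibrium and leaves a free methyl ketone.

**Step 9**
Reactants: 12 triethylsilyl ether of 11
Product: 13 trimethylsilyl enol ether of 12
Conditions: Me3SiOTf, Et3N, CH2Cl2, −78 to 0 °C
Reagents that add atoms: trimethylsilyl trifluoromethanesulfonate, C[Si](C)(C)OS(=O)(=O)C(F)(F)F
Why: soft enolisation can take place only toward the methyl group, because C5 is an epoxide carbon, and gives the epoxy enol silane.

**Step 10**
Reactants: 13 trimethylsilyl enol ether of 12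
Product: 15 cis-fused hydroxy ketone cycloadduct, via trimethylsilyl ether cycloadduct 14 (not isolated)
Conditions: Me3SiOTf (10 mol%), CH2Cl2, −78 °C; then citric acid, MeOH, 0 °C
Reagents that add atoms: none
Why: Me3SiOTf silylates the epoxide oxygen and the C5–O bond is broken with the help of the enol silane, so that C5–C6–C7 reacts as a 2-silyloxyallyl cation with the tethered diene in an asynchronous (4+3) cycloaddition (C5–C1 first, then C7–C8), after which loss of the silyl group from the C6 oxocarbenium ion returns the catalyst; the closest known reaction type is the silyl-triflate-catalysed intramolecular (4+3) cycloaddition of epoxy enol silanes with tethered dienes, a member of the oxyallyl cation (4+3) family. The cyclopentane closes by attack of the diene terminus C1 on C5 through the three-atom tether C2–C3–C4 (5-exo, the C1=C10 bond and the allyl unit both lying outside the new ring), and the cycloheptenone is the ring of the (4+3) union, completed by the C7–C8 bond. C5 is set by backside displacement of the epoxide oxygen (inversion), which puts the C6 arm cis to the C4 oxygen, while C4 keeps the configuration of the epoxide. C1 is set by the tether: the C2 oxygen, cis to the C4 oxygen, should lie in the diene plane (inside-alkoxy conformation) with the isopropyl group on the other face, so the diene arm should bond on the face of the C6 arm and give the cis ring fusion. C8 follows from suprafacial addition to the (E,E)-diene, which places H-8 cis to the C1 methyl group. The step needs ionisation at C5 and not at the tertiary C4 (secured by conjugation of C5 with the enol silane) and seven-ring closure at C8 in preference to five-ring closure at C10 (favoured by a concerted, compact transition state at −78 °C).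

**Step 11**
Reactants: 15 cis-fused hydroxy ketone cycloadduct
Product: 16 4β,6α-diol
Conditions: Me4NBH(OAc)3, MeCN/AcOH, −30 °C
Reagents that add atoms: none
Why: Evans–Saksena hydroxyl-directed reduction, in which the borohydride bound to the 4β-oxygen delivers hydride to the concave β face of C6 and should give the 6α-alcohol; the reagent does not reduce a ketone without this direction.

**Step 12**
Reactants: 16 4β,6α-diol
Product: 18 8α,9α-epoxy-4β,6α,10α-triol 2-triethylsilyl ether, via allylic hydroperoxide 17 (not isolated)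
Conditions: O2, hν, 5,10,15,20-tetraphenylporphyrin (cat.), CH2Cl2, −10 °C; then Ti(OiPr)4 (0.3 equiv), 0 °C
Reagents that add atoms: dioxygen, O=O
Why: Schenck ene reaction of singlet oxygen, for which H-8 on the convex α face is the only allylic hydrogen, so oxygen must enter at C10 from the α face with shift of the alkene to C8=C9; titanium-mediated oxygen transfer from the hydroperoxide (hydroxy-epoxidation) then epoxidises syn to the 10α-oxygen.

**Step 13**
Reactants: 18 8α,9α-epoxy-4β,6α,10α-triol 2-triethylsilyl ether; 19 angelic acid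
Product: 20 6α-angelate of 18
Conditions: 19 (1.2 equiv), 2,4,6-trichlorobenzoyl chloride (1.2 equiv), Et3N, toluene, rt; then 18, 40 °C
Reagents that add atoms: none
Why: Yamaguchi-type mixed-anhydride esterification without nucleophilic catalyst, which should keep the (Z)-geometry, is run with a limiting amount of the anhydride so that the C6 hydroxyl (flanked by a CH2 and a CH) reacts before the neopentyl C10 hydroxyl and the tertiary 4-hydroxyl, and any C10 monoester formed would converge on 21 in step 14.

**Step 14**
Reactants: 20 6α-angelate of 18; 19 angelic acid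
Product: 21 6α,10α-bis(angelate) 2-triethylsilyl ether
Conditions: 19 (5 equiv), 2,4,6-trichlorobenzoyl chloride (5 equiv), Et3N, toluene, rt; then 20, 80 °C
Reagents that add atoms: none
Why: the same mixed-anhydride esterification with excess reagent at higher temperature should acylate the hindered C10 hydroxyl (between the quaternary C1 and the epoxide) without Z-to-E isomerisation, while the tertiary 4-hydroxyl and the silyl-protected 2-oxygen stay untouched.

**Step 15**
Reactants: 21 6α,10α-bis(angelate) 2-triethylsilyl ether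
Product: 22 target CNP0265715.2
Conditions: HF·pyridine, pyridine, THF, 0 °C
Reagents that add atoms: none
Why: buffered fluoride cleavage of the secondary triethylsilyl ether, mild enough for the epoxide and the angelates.

**Compound list**

1 | (E)-but-2-enal (crotonaldehyde) | C/C=C/C=O | starting material
2 | 2-(triphenylphosphoranylidene)propanal | CC(C=O)=P(c1ccccc1)(c1ccccc1)c1ccccc1 | starting material
3 | (2E,4E)-2-methylhexa-2,4-dienal | C/C=C/C=C(\C)C=O | intermediate
4 | 3-methylbutan-2-one | CC(C)C(C)=O | starting material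
5 | 3-methyl-2-(trimethylsilyloxy)but-1-ene | CC(C)C(=C)O[Si](C)(C)C | intermediate
6 | (5S,6E,8E)-5-hydroxy-2,6-dimethyldeca-6,8-dien-3-one | C/C=C/C=C(\C)[C@@H](O)CC(=O)C(C)C | intermediate
7 | 2-(diethoxyphosphoryl)acetic acid | OC(=O)CP(=O)(OCC)OCC | starting material
8 | (5S,6E,8E)-2,6-dimethyl-3-oxodeca-6,8-dien-5-yl 2-(diethoxyphosphoryl)acetate | C/C=C/C=C(\C)[C@@H](OC(=O)CP(=O)(OCC)OCC)CC(=O)C(C)C | intermediate
9 | (6S)-6-[(2E,4E)-hexa-2,4-dien-2-yl]-4-(propan-2-yl)-5,6-dihydro-2H-pyran-2-one | C/C=C/C=C(\C)[C@@H]1CC(C(C)C)=CC(=O)O1 | intermediate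
10 | (1R,4S,6S)-4-[(2E,4E)-hexa-2,4-dien-2-yl]-6-(propan-2-yl)-3,7-dioxabicyclo[4.1.0]heptan-2-one (epoxide trans to the dienyl group) | C/C=C/C=C(\C)[C@@H]1C[C@@]2(C(C)C)O[C@H]2C(=O)O1 | intermediate
11 | 1-{(2R,3S)-3-[(2S,3E,5E)-2-hydroxy-3-methylhepta-3,5-dien-1-yl]-3-(propan-2-yl)oxiran-2-yl}ethan-1-one (in equilibrium with its lactol) | C/C=C/C=C(\C)[C@H](C[C@@]1(C(C)C)O[C@H]1C(C)=O)O | intermediate
12 | triethylsilyl ether of 11: 1-{(2R,3S)-3-[(2S,3E,5E)-3-methyl-2-(triethylsilyloxy)hepta-3,5-dien-1-yl]-3-(propan-2-yl)oxiran-2-yl}ethan-1-one | C/C=C/C=C(\C)[C@H](C[C@@]1(C(C)C)O[C@H]1C(C)=O)O[Si](CC)(CC)CC | intermediate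
13 | trimethylsilyl enol ether of 12: (2S,3R)-oxirane bearing isopropyl and the (2S,3E,5E)-3-methyl-2-(triethylsilyloxy)hepta-3,5-dien-1-yl chain on C2 and 1-(trimethylsilyloxy)ethenyl on C3 | C/C=C/C=C(\C)[C@H](C[C@@]1(C(C)C)O[C@H]1C(=C)O[Si](C)(C)C)O[Si](CC)(CC)CC | intermediate
14 | cis-fused cycloadduct as C4 trimethylsilyl ether: C6 ketone, C9=C10 alkene, 1α-methyl, 5α-H, 2β-triethylsilyloxy, 4β-trimethylsilyloxy, 4α-isopropyl, 8β-methyl | O=C1C[C@@H](C)C=C[C@@]2(C)[C@@H](O[Si](CC)(CC)CC)C[C@](O[Si](C)(C)C)(C(C)C)[C@@H]12 | intermediate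
15 | (1S,3S,3aS,6R,8aR)-3-hydroxy-6,8a-dimethyl-3-(propan-2-yl)-1-(triethylsilyloxy)-2,3,3a,5,6,8a-hexahydroazulen-4(1H)-one (cis-fused; 4β-hydroxy, 2β-silyloxy, 8β-methyl in the route numbering) | O=C1C[C@@H](C)C=C[C@@]2(C)[C@@H](O[Si](CC)(CC)CC)C[C@](O)(C(C)C)[C@@H]12 | intermediate
16 | (1S,3S,3aR,4R,6R,8aR)-6,8a-dimethyl-3-(propan-2-yl)-1-(triethylsilyloxy)-1,2,3,3a,4,5,6,8a-octahydroazulene-3,4-diol (4β,6α-diol in the route numbering) | O[C@@H]1C[C@@H](C)C=C[C@@]2(C)[C@@H](O[Si](CC)(CC)CC)C[C@](O)(C(C)C)[C@@H]12 | intermediate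
17 | 10α-hydroperoxide with C8=C9 alkene; 4β,6α-diol; 2β-triethylsilyloxy | O[C@@H]1CC(C)=C[C@H](OO)[C@@]2(C)[C@@H](O[Si](CC)(CC)CC)C[C@](O)(C(C)C)[C@@H]12 | intermediate
18 | 8α,9α-epoxy-4β,6α,10α-triol with 2β-triethylsilyloxy and 8β-methyl | O[C@@H]1C[C@]2(C)O[C@@H]2[C@H](O)[C@@]2(C)[C@@H](O[Si](CC)(CC)CC)C[C@](O)(C(C)C)[C@@H]12 | intermediate
19 | angelic acid, (Z)-2-methylbut-2-enoic acid | C/C=C(/C)C(=O)O | starting material
20 | 6α-angelate of 18: 6α-[(Z)-2-methylbut-2-enoyloxy]-8α,9α-epoxy-4β,10α-dihydroxy-2β-(triethylsilyloxy) compound | C/C=C(/C)C(=O)O[C@@H]1C[C@]2(C)O[C@@H]2[C@H](O)[C@@]2(C)[C@@H](O[Si](CC)(CC)CC)C[C@](O)(C(C)C)[C@@H]12 | intermediate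
21 | 6α,10α-bis[(Z)-2-methylbut-2-enoyloxy]-8α,9α-epoxy-4β-hydroxy-2β-(triethylsilyloxy) compound | C/C=C(/C)C(=O)O[C@@H]1C[C@]2(C)O[C@@H]2[C@H](OC(=O)/C(C)=C\C)[C@@]2(C)[C@@H](O[Si](CC)(CC)CC)C[C@](O)(C(C)C)[C@@H]12 | intermediate
22 | CNP0265715.2: (1R,2S,4S,5R,6R,8S,9R,10R)-6,10-bis(angeloyloxy)-8,9-epoxy-cis-fused daucane-2,4-diol | C/C=C(/C)C(=O)O[C@@H]1C[C@]2(C)O[C@@H]2[C@H](OC(=O)/C(C)=C\C)[C@@]2(C)[C@@H](O)C[C@](O)(C(C)C)[C@@H]12 | target

**Count.** Total steps: 15. Longest linear sequence: 14 (steps 1 and 3 to 15; step 2 is a one-step side branch).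

**Steps most likely to fail**

Step 10. The silylated epoxide may ionise at the tertiary carbon C4 and rearrange, the cation may close stepwise onto C10 to a five-membered ring, or the diene may bond on its other face and give the trans fusion. The fallback makes the oxyallyl cation from an α-chloro ketone (Föhlisch-type (4+3) cycloaddition), so that no epoxide has to open in the ring-forming event. It sets out from 12. Reductive opening of the epoxy ketone at C5 with the phenylselenide reagent from (PhSe)2 and NaBH4 (AcOH, EtOH) should give the β-hydroxy ketone F1. LiN(iPr)2 (2.2 equiv) followed by Me3SiCl (THF, −78 to 0 °C) should silylate the C4 alkoxide and the kinetic methyl-side enolate and give the bis(trimethylsilyl) compound F2. N-Chlorosuccinimide gives the chloromethyl ketone F3. Et3N in LiClO4/Et2O then enolises toward C5, chloride leaves, and the intramolecular (4+3) cycloaddition should give 14, which is desilylated as in step 10 to come back to the route at 15. In this variant C5 is set by the tether and not by inversion.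

Step 12. The ene reaction of singlet oxygen with a 1,2-disubstituted ring alkene is slow, so photo-oxidative degradation may outrun conversion. The fallback does the allylic transposition by epoxide isomerisation and sets out from 16. 3-Chloroperbenzoic acid (NaHCO3, CH2Cl2) should epoxidise C9=C10 from the convex α face to the 9α,10α-epoxide F4. The aluminium amide made from Et2AlCl and lithium 2,2,6,6-tetramethylpiperidide removes the syn proton H-8 and should give the allylic alcohol F5 (10α-hydroxyl, C8=C9). VO(acac)2 with tBuOOH then epoxidises syn to the hydroxyl and comes back to the route at 18.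

Step 14. Acylation of the hindered C10 hydroxyl (between a quaternary carbon and the epoxide) may be slow enough for the angeloyl unit to isomerise to the (E)-tigloyl isomer. The fallback builds the (Z)-alkene after the ester bond and sets out from 20. The C10 hydroxyl is esterified with 2-[bis(2,2,2-trifluoroethoxy)phosphoryl]propanoic acid (N,N'-dicyclohexylcarbodiimide, 4-(dimethylamino)pyridine, CH2Cl2) to the C10 phosphonopropanoate F6. Still–Gennari olefination (KN(SiMe3)2, 18-crown-6, THF, −78 °C; acetaldehyde) should give the (Z)-2-methylbut-2-enoate and comes back to the route at 21.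

**Further compounds**

F1 | step 10 | β-hydroxy ketone from reductive opening of 12 at C5 (C4 tertiary alcohol, C5 methylene, C2 triethylsilyl ether) | C/C=C/C=C(\C)[C@H](C[C@](O)(C(C)C)CC(C)=O)O[Si](CC)(CC)CC
F2 | step 10 | C4 trimethylsilyl ether and methyl-side trimethylsilyl enol ether of F1 | C/C=C/C=C(\C)[C@H](C[C@](O[Si](C)(C)C)(C(C)C)CC(=C)O[Si](C)(C)C)O[Si](CC)(CC)CC
F3 | step 10 | chloromethyl ketone (C7 chloride) with C4 trimethylsilyl ether | C/C=C/C=C(\C)[C@H](C[C@](O[Si](C)(C)C)(C(C)C)CC(=O)CCl)O[Si](CC)(CC)CC
F4 | step 12 | 9α,10α-epoxide of 16 | O[C@@H]1C[C@@H](C)[C@@H]2O[C@@H]2[C@@]2(C)[C@@H](O[Si](CC)(CC)CC)C[C@](O)(C(C)C)[C@@H]12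
F5 | step 12 | allylic alcohol with 10α-hydroxyl and C8=C9 alkene | O[C@@H]1CC(C)=C[C@H](O)[C@@]2(C)[C@@H](O[Si](CC)(CC)CC)C[C@](O)(C(C)C)[C@@H]12
F6 | step 14 | 10α-{2-[bis(2,2,2-trifluoroethoxy)phosphoryl]propanoate} of 20 (6α-angelate retained) | C/C=C(/C)C(=O)O[C@@H]1C[C@]2(C)O[C@@H]2[C@H](OC(=O)C(C)P(=O)(OCC(F)(F)F)OCC(F)(F)F)[C@@]2(C)[C@@H](O[Si](CC)(CC)CC)C[C@](O)(C(C)C)[C@@H]12
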